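**Strategy.** Everything rests on cutting the C14'–C15' bond of the polyene. This divides the C40 skeleton into a ring B C18 trienediyne (12) ending in the only terminal alkyne, C13'≡C14', and a ring A C21 pentaenyl iodide (25) carrying the silylated 3,5,6-triol. In one operation, methylalumination and palladium/zinc coupling add the C13' methyl, fix the 13'E geometry and join C14' to C15'. The step exploits the methyl-branched trisubstituted C13'=C14' alkene beside the central C15=C15' bond, and the contrast between the exposed terminal alkyne and the internal C7'≡C8' alkyne shielded by ring B. Both halves derive from one enone, silyl ether 3 of (S)-phorenol.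

Key step: step 19

Assumption: the (S,S)-configured ruthenium catalyst of step 1 is taken to give the (4S)-alcohol, as it does with aryl and alkenyl ketones (the antipodal ligand would be used otherwise); locants in the Why lines follow carotenoid numbering, primed for the ring B half.

**Step 1**
Reactants: 1 2,6,6-trimethylcyclohex-2-ene-1,4-dione (ketoisophorone)
Product: 2 (4S)-4-hydroxy-2,6,6-trimethylcyclohex-2-en-1-one
Conditions: RuCl[(S,S)-TsDPEN](p-cymene) (1 mol%), HCO2H/Et3N (5:2), CH2Cl2, 25 °C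
Reagents that add atoms: none
Why: Noyori asymmetric transfer hydrogenation should reduce only the C4 carbonyl, because the C1 carbonyl is walled in by the gem-dimethyl carbon and the methyl-bearing alkene carbon, and the chiral Ru–H/N–H catalyst should select the enantioface that gives the (4S)-carbinol, the centre that becomes C3 and C3'.

**Step 2**
Reactants: 2 (4S)-4-hydroxy-2,6,6-trimethylcyclohex-2-en-1-one
Product: 3 (4S)-4-(tert-butyldimethylsilyloxy)-2,6,6-trimethylcyclohex-2-en-1-one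
Conditions: TBSCl, imidazole, DMF, 25 °C
Reagents that add atoms: tert-butyldimethylsilyl chloride, CC(C)(C)[Si](C)(C)Cl
Why: Imidazole-promoted silylation of a secondary alcohol is standard, and this silyl ether should outlast every base, hydride and organometallic reagent used later.

**Step 3**
Reactants: 3 (4S)-4-(tert-butyldimethylsilyloxy)-2,6,6-trimethylcyclohex-2-en-1-one
Product: 5 (4R)-4-(tert-butyldimethylsilyloxy)-2,6,6-trimethylcyclohex-1-en-1-yl trifluoromethanesulfonate, via lithium enolate 4 (not isolated)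
Conditions: LiBH(s-Bu)3, THF, −78 °C; then PhNTf2, −78 → 25 °C
Reagents that add atoms: N-phenylbis(trifluoromethanesulfonimide), O=S(=O)(N(c1ccccc1)S(=O)(=O)C(F)(F)F)C(F)(F)F
Why: Reductive triflation of an enone: the bulky borohydride should add hydride to the unsubstituted β-carbon of the α-methyl enone (the carbonyl is too hindered for 1,2-attack), giving one regiodefined tetrasubstituted enolate that the triflimide sulfonylates on oxygen, with the silyloxy-bearing centre untouched.

**Step 4**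
Reactants: 5 (4R)-4-(tert-butyldimethylsilyloxy)-2,6,6-trimethylcyclohex-1-en-1-yl trifluoromethanesulfonate; 6 (2E)-3-methylpent-2-en-4-yn-1-ol
Product: 7 (2E)-5-[(4R)-4-(tert-butyldimethylsilyloxy)-2,6,6-trimethylcyclohex-1-en-1-yl]-3-methylpent-2-en-4-yn-1-ol
Conditions: PdCl2(PPh3)2 (5 mol%), CuI (10 mol%), i-Pr2NH, DMF, 50 °C
Reagents that add atoms: none
Why: Sonogashira coupling of the enol triflate with the terminal alkyne forms the C6'–C7' bond under mild amine base, tolerates the free primary alcohol and keeps the E geometry already present in 6.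

**Step 5**
Reactants: 7 (2E)-5-[(4R)-4-(tert-butyldimethylsilyloxy)-2,6,6-trimethylcyclohex-1-en-1-yl]-3-methylpent-2-en-4-yn-1-ol
Product: 8 (2E)-5-[(4R)-4-(tert-butyldimethylsilyloxy)-2,6,6-trimethylcyclohex-1-en-1-yl]-3-methylpent-2-en-4-ynal
Conditions: MnO2, CH2Cl2, 25 °C
Reagents that add atoms: none
Why: MnO2 oxidises allylic alcohols selectively to enals under neutral conditions and leaves the silyl ether, the alkyne and the alkene geometry alone.

**Step 6**
Reactants: 8 (2E)-5-[(4R)-4-(tert-butyldimethylsilyloxy)-2,6,6-trimethylcyclohex-1-en-1-yl]-3-methylpent-2-en-4-ynal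
Product: 9 (1E,3E)-6-[(4R)-4-(tert-butyldimethylsilyloxy)-2,6,6-trimethylcyclohex-1-en-1-yl]-1-iodo-4-methylhexa-1,3-dien-5-yne
Conditions: CrCl2 (6 equiv), CHI3 (2 equiv), THF, 0 °C, dark
Reagents that add atoms: iodoform, IC(I)I
Why: Takai olefination: the geminal dichromium reagent formed from CHI3 and CrCl2 adds to the aldehyde and eliminates to the (E)-alkenyl iodide, conjugated aldehydes being the most E-selective substrates, which creates C11'=C12' and the handle for C13'.

**Step 7**
Reactants: 9 (1E,3E)-6-[(4R)-4-(tert-butyldimethylsilyloxy)-2,6,6-trimethylcyclohex-1-en-1-yl]-1-iodo-4-methylhexa-1,3-dien-5-yne; 10 ethynyltrimethylsilane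
Product: 11 [(3E,5E)-8-[(4R)-4-(tert-butyldimethylsilyloxy)-2,6,6-trimethylcyclohex-1-en-1-yl]-6-methylocta-3,5-diene-1,7-diyn-1-yl]trimethylsilane
Conditions: Pd(PPh3)4 (5 mol%), CuI (10 mol%), i-Pr2NH, THF, 25 °C
Reagents that add atoms: none
Why: Sonogashira coupling of the alkenyl iodide proceeds with retention of the E geometry and forms the C12'–C13' bond, the silyl cap preventing double coupling.

**Step 8**
Reactants: 11 [(3E,5E)-8-[(4R)-4-(tert-butyldimethylsilyloxy)-2,6,6-trimethylcyclohex-1-en-1-yl]-6-methylocta-3,5-diene-1,7-diyn-1-yl]trimethylsilane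
Product: 12 (3E,5E)-1-[(4R)-4-(tert-butyldimethylsilyloxy)-2,6,6-trimethylcyclohex-1-en-1-yl]-3-methylocta-3,5-diene-1,7-diyne (ring B C18 terminal alkyne)
Conditions: K2CO3, MeOH/THF, 0 → 25 °C
Reagents that add atoms: none
Why: Carbonate-catalysed methanolysis cleaves only the alkynyl C–Si bond and frees the terminal C13'≡C14' alkyne, the secondary silyl ether being inert to these conditions.

**Step 9**
Reactants: 3 (4S)-4-(tert-butyldimethylsilyloxy)-2,6,6-trimethylcyclohex-2-en-1-one; 6 (2E)-3-methylpent-2-en-4-yn-1-ol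
Product: 14 (1S,4S)-4-(tert-butyldimethylsilyloxy)-1-[(3E)-5-hydroxy-3-methylpent-3-en-1-yn-1-yl]-2,6,6-trimethylcyclohex-2-en-1-ol, via dilithio enynol 13 (not isolated)
Conditions: 6, n-BuLi (2 equiv), THF, −78 → 0 °C; then 3, −78 → 0 °C; aq. NH4Cl
Reagents that add atoms: none
Why: Acetylide 1,2-addition to a ketone that cannot enolise: the enone should adopt the half-chair with the C3 silyloxy group pseudo-equatorial (the other one places it syn-axial to a C1 methyl), so the pseudo-axial C1 methyl blocks one face and the slim nucleophile enters axially on the face cis to the silyloxy group, which sets C6 with its hydroxyl trans to the C3 oxygen.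

**Step 10**
Reactants: 14 (1S,4S)-4-(tert-butyldimethylsilyloxy)-1-[(3E)-5-hydroxy-3-methylpent-3-en-1-yn-1-yl]-2,6,6-trimethylcyclohex-2-en-1-ol
Product: 15 (2E)-5-[(1S,4S)-4-(tert-butyldimethylsilyloxy)-1-hydroxy-2,6,6-trimethylcyclohex-2-en-1-yl]-3-methylpent-2-en-4-yn-1-yl acetate
Conditions: Ac2O, pyridine, CH2Cl2, 0 °C
Reagents that add atoms: acetic anhydride, CC(=O)OC(C)=O
Why: Acetic anhydride with pyridine acylates the primary allylic alcohol and not the hindered tertiary one, so that only the C6 hydroxyl is left to direct the next oxidation.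

**Step 11**
Reactants: 15 (2E)-5-[(1S,4S)-4-(tert-butyldimethylsilyloxy)-1-hydroxy-2,6,6-trimethylcyclohex-2-en-1-yl]-3-methylpent-2-en-4-yn-1-yl acetate
Product: 16 (2E)-5-[(1R,2R,5S,6R)-5-(tert-butyldimethylsilyloxy)-2-hydroxy-1,3,3-trimethyl-7-oxabicyclo[4.1.0]heptan-2-yl]-3-methylpent-2-en-4-yn-1-yl acetate (epoxide oxygen cis to the tertiary hydroxyl and trans to the silyloxy group)
Conditions: VO(acac)2 (5 mol%), t-BuOOH, toluene, 0 → 25 °C
Reagents that add atoms: tert-butyl hydroperoxide, CC(C)(C)OO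
Why: Hydroxyl-directed epoxidation: the vanadate ester of the tertiary allylic C6 alcohol delivers the peroxide oxygen to the face of C4=C5 on which the hydroxyl sits, which is also the face away from the neighbouring silyloxy group, so C4 and C5 are set cis to the C6 oxygen while the enyne, which has no free directing hydroxyl, should not react.

**Step 12**
Reactants: 16 (2E)-5-[(1R,2R,5S,6R)-5-(tert-butyldimethylsilyloxy)-2-hydroxy-1,3,3-trimethyl-7-oxabicyclo[4.1.0]heptan-2-yl]-3-methylpent-2-en-4-yn-1-yl acetate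
Product: 17 (1S,2R,4S)-4-(tert-butyldimethylsilyloxy)-1-[(1E,3E)-5-hydroxy-3-methylpenta-1,3-dien-1-yl]-2,6,6-trimethylcyclohexane-1,2-diol
Conditions: LiAlH4, THF, 0 °C → reflux; aq. potassium sodium tartrate
Reagents that add atoms: none
Why: One hydride reagent does three standard jobs: it cleaves the acetate, it reduces the propargylic alkyne by alkoxide-directed trans-hydroalumination to the 7E alkene, and it opens the trisubstituted epoxide by SN2 attack at the less substituted C4 in the trans-diaxial sense, which leaves the C5–O bond intact and so gives the cis-5,6-diol with the configuration fixed in steps 9 and 11.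

**Step 13**
Reactants: 17 (1S,2R,4S)-4-(tert-butyldimethylsilyloxy)-1-[(1E,3E)-5-hydroxy-3-methylpenta-1,3-dien-1-yl]-2,6,6-trimethylcyclohexane-1,2-diol
Product: 18 (2E,4E)-5-[(1S,2R,4S)-4-(tert-butyldimethylsilyloxy)-1,2-dihydroxy-2,6,6-trimethylcyclohexyl]-3-methylpenta-2,4-dienal
Conditions: MnO2, CH2Cl2, 25 °C
Reagents that add atoms: none
Why: MnO2 oxidises only the primary allylic alcohol to the dienal, since the two tertiary hydroxyls cannot be oxidised.

**Step 14**
Reactants: 18 (2E,4E)-5-[(1S,2R,4S)-4-(tert-butyldimethylsilyloxy)-1,2-dihydroxy-2,6,6-trimethylcyclohexyl]-3-methylpenta-2,4-dienal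
Product: 19 (2E,4E)-5-[(1S,2R,4S)-4-(tert-butyldimethylsilyloxy)-2,6,6-trimethyl-1,2-bis(trimethylsilyloxy)cyclohexyl]-3-methylpenta-2,4-dienal
Conditions: TMSOTf (3 equiv), 2,6-lutidine (5 equiv), CH2Cl2, −78 → 0 °C
Reagents that add atoms: trimethylsilyl trifluoromethanesulfonate, C[Si](C)(C)OS(=O)(=O)C(F)(F)F
Why: A silyl triflate with a hindered pyridine base silylates even crowded tertiary alcohols at low temperature, and doing so on the electron-poor dienal, where an allylic cation at C6 is disfavoured, should keep ionisation of the tertiary allylic centre at bay.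

**Step 15**
Reactants: 19 (2E,4E)-5-[(1S,2R,4S)-4-(tert-butyldimethylsilyloxy)-2,6,6-trimethyl-1,2-bis(trimethylsilyloxy)cyclohexyl]-3-methylpenta-2,4-dienal; 20 ethyl (2E)-4-(diethoxyphosphoryl)-3-methylbut-2-enoate
Product: 22 ethyl (2E,4E,6E,8E)-9-[(1S,2R,4S)-4-(tert-butyldimethylsilyloxy)-2,6,6-trimethyl-1,2-bis(trimethylsilyloxy)cyclohexyl]-3,7-dimethylnona-2,4,6,8-tetraenoate, via lithiated phosphonate 21 (not isolated)
Conditions: 20, n-BuLi, DMPU, THF, −78 °C; then 19, −78 → 0 °C
Reagents that add atoms: none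
Why: Horner–Wadsworth–Emmons olefination with the C5 phosphonate anion forms C11=C12 with E selectivity and brings in C12–C15 with the C20 methyl; low temperature and DMPU should keep the 13E geometry of the reagent, and any 13Z isomer would be removed by chromatography.

**Step 16**
Reactants: 22 ethyl (2E,4E,6E,8E)-9-[(1S,2R,4S)-4-(tert-butyldimethylsilyloxy)-2,6,6-trimethyl-1,2-bis(trimethylsilyloxy)cyclohexyl]-3,7-dimethylnona-2,4,6,8-tetraenoate
Product: 23 (2E,4E,6E,8E)-9-[(1S,2R,4S)-4-(tert-butyldimethylsilyloxy)-2,6,6-trimethyl-1,2-bis(trimethylsilyloxy)cyclohexyl]-3,7-dimethylnona-2,4,6,8-tetraen-1-ol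
Conditions: i-Bu2AlH, CH2Cl2, −78 °C; aq. potassium sodium tartrate
Reagents that add atoms: none
Why: i-Bu2AlH reduces the conjugated ester to the allylic alcohol without conjugate reduction and without touching the silyl ethers.

**Step 17**
Reactants: 23 (2E,4E,6E,8E)-9-[(1S,2R,4S)-4-(tert-butyldimethylsilyloxy)-2,6,6-trimethyl-1,2-bis(trimethylsilyloxy)cyclohexyl]-3,7-dimethylnona-2,4,6,8-tetraen-1-ol
Product: 24 (2E,4E,6E,8E)-9-[(1S,2R,4S)-4-(tert-butyldimethylsilyloxy)-2,6,6-trimethyl-1,2-bis(trimethylsilyloxy)cyclohexyl]-3,7-dimethylnona-2,4,6,8-tetraenal (ring A C20 aldehyde)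
Conditions: MnO2, CH2Cl2, 25 °C, dark
Reagents that add atoms: none
Why: MnO2 oxidation of the polyenyl allylic alcohol gives the tetraenal under neutral conditions that the silyl ethers tolerate.

**Step 18**
Reactants: 24 (2E,4E,6E,8E)-9-[(1S,2R,4S)-4-(tert-butyldimethylsilyloxy)-2,6,6-trimethyl-1,2-bis(trimethylsilyloxy)cyclohexyl]-3,7-dimethylnona-2,4,6,8-tetraenal
Product: 25 (1S,2R,4S)-4-(tert-butyldimethylsilyloxy)-1-[(1E,3E,5E,7E,9E)-10-iodo-3,7-dimethyldeca-1,3,5,7,9-pentaen-1-yl]-2,6,6-trimethyl-1,2-bis(trimethylsilyloxy)cyclohexane (ring A C21 pentaenyl iodide)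
Conditions: CrCl2 (6 equiv), CHI3 (2 equiv), THF, 0 °C, dark
Reagents that add atoms: iodoform, IC(I)I
Why: Takai olefination as in step 6 converts the conjugated aldehyde into the (E)-alkenyl iodide, adding C15' and the iodine needed for the coupling, and the trivalent chromium salts formed are not acidic enough to harm the silyl ethers.

**Step 19**
Reactants: 12 (3E,5E)-1-[(4R)-4-(tert-butyldimethylsilyloxy)-2,6,6-trimethylcyclohex-1-en-1-yl]-3-methylocta-3,5-diene-1,7-diyne; 26 trimethylaluminium; 25 ring A C21 pentaenyl iodide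
Product: 29 (3S,5R,6S,3'R)-3,3'-bis(tert-butyldimethylsilyloxy)-5,6-bis(trimethylsilyloxy)-7',8'-didehydro-5,6-dihydro-β,β-carotene, via alkenyldimethylalane 27 (not isolated), via alkenylzinc chloride 28 (not isolated)
Conditions: 12, AlMe3 (2 equiv), Cp2ZrCl2 (0.25 equiv), CH2Cl2, 0 → 25 °C; evaporate, THF; then 25, ZnCl2 (1 equiv), Pd(PPh3)4 (5 mol%), 25 °C, dark
Reagents that add atoms: none
Why: Cp2ZrCl2 and AlMe3 form a chloride-bridged Zr–Al methyl species that adds methyl and metal syn across the terminal C13'≡C14' alkyne, methyl to the internal carbon C13', giving the (E)-alkenylalane 27; after the chlorinated solvent is exchanged for THF, ZnCl2 takes over the alkenyl group (28), zerovalent palladium inserts into the C15'–I bond of 25, the alkenyl group passes from zinc to palladium, and reductive elimination forms C14'–C15' with retention at both alkenes. The closest known reaction type is the zirconium-catalysed methylalumination of terminal enynes followed by palladium-catalysed alkenyl–alkenyl Negishi coupling, as used for polyene chains. No ring is closed and no stereocentre is formed; the step defines only the 13'E geometry, which follows from syn carbometalation. The selectivities needed are methyl to C13' and not C14' (secured by the polarity and steric bias of a terminal alkyne), reaction at C13'≡C14' and not at C7'≡C8' (which is internal and flanked by the ring B gem-dimethyl carbon and C9'), and freedom from protonolysis or ionisation (all four oxygens are silylated, and the Lewis-acidic Zr/Al mixture meets 25 only after THF has been added, which protects the tertiary allylic C6 silyl ether).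

**Step 20**
Reactants: 29 (3S,5R,6S,3'R)-3,3'-bis(tert-butyldimethylsilyloxy)-5,6-bis(trimethylsilyloxy)-7',8'-didehydro-5,6-dihydro-β,β-carotene
Product: 30 (3S,5R,6S,3'R)-7',8'-didehydro-5,6-dihydro-β,β-carotene-3,5,6,3'-tetrol
Conditions: Bu4NF/AcOH (1:1, 8 equiv), THF, 0 → 25 °C, dark
Reagents that add atoms: none
Why: Fluoride buffered with acetic acid cleaves all four Si–O bonds (the tertiary trimethylsilyl ethers fast, the secondary tert-butyldimethylsilyl ethers more slowly) without the basicity or acidity that could isomerise the polyene or ionise the tertiary allylic C6 alcohol.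

**Compound list**

1 | 2,6,6-trimethylcyclohex-2-ene-1,4-dione (ketoisophorone) | CC1=CC(=O)CC(C)(C)C1=O | starting material
2 | (4S)-4-hydroxy-2,6,6-trimethylcyclohex-2-en-1-one ((S)-phorenol) | CC1=C[C@@H](O)CC(C)(C)C1=O | intermediate
3 | (4S)-4-(tert-butyldimethylsilyloxy)-2,6,6-trimethylcyclohex-2-en-1-one | CC1=C[C@@H](O[Si](C)(C)C(C)(C)C)CC(C)(C)C1=O | intermediate
4 | lithium (4R)-4-(tert-butyldimethylsilyloxy)-2,6,6-trimethylcyclohex-1-en-1-olate | CC1=C([O-])C(C)(C)C[C@H](O[Si](C)(C)C(C)(C)C)C1.[Li+] | intermediate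
5 | (4R)-4-(tert-butyldimethylsilyloxy)-2,6,6-trimethylcyclohex-1-en-1-yl trifluoromethanesulfonate | CC1=C(OS(=O)(=O)C(F)(F)F)C(C)(C)C[C@H](O[Si](C)(C)C(C)(C)C)C1 | intermediate
6 | (2E)-3-methylpent-2-en-4-yn-1-ol | C#C/C(C)=C/CO | starting material
7 | (2E)-5-[(4R)-4-(tert-butyldimethylsilyloxy)-2,6,6-trimethylcyclohex-1-en-1-yl]-3-methylpent-2-en-4-yn-1-ol | CC1=C(C#C/C(C)=C/CO)C(C)(C)C[C@H](O[Si](C)(C)C(C)(C)C)C1 | intermediate
8 | (2E)-5-[(4R)-4-(tert-butyldimethylsilyloxy)-2,6,6-trimethylcyclohex-1-en-1-yl]-3-methylpent-2-en-4-ynal | CC1=C(C#C/C(C)=C/C=O)C(C)(C)C[C@H](O[Si](C)(C)C(C)(C)C)C1 | intermediate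
9 | (1E,3E)-6-[(4R)-4-(tert-butyldimethylsilyloxy)-2,6,6-trimethylcyclohex-1-en-1-yl]-1-iodo-4-methylhexa-1,3-dien-5-yne | CC1=C(C#C/C(C)=C/C=C/I)C(C)(C)C[C@H](O[Si](C)(C)C(C)(C)C)C1 | intermediate
10 | ethynyltrimethylsilane | C#C[Si](C)(C)C | starting material
11 | [(3E,5E)-8-[(4R)-4-(tert-butyldimethylsilyloxy)-2,6,6-trimethylcyclohex-1-en-1-yl]-6-methylocta-3,5-diene-1,7-diyn-1-yl]trimethylsilane | CC1=C(C#C/C(C)=C/C=C/C#C[Si](C)(C)C)C(C)(C)C[C@H](O[Si](C)(C)C(C)(C)C)C1 | intermediate
12 | (3E,5E)-1-[(4R)-4-(tert-butyldimethylsilyloxy)-2,6,6-trimethylcyclohex-1-en-1-yl]-3-methylocta-3,5-diene-1,7-diyne (ring B C18 terminal alkyne) | CC1=C(C#C/C(C)=C/C=C/C#C)C(C)(C)C[C@H](O[Si](C)(C)C(C)(C)C)C1 | intermediate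
13 | dilithium salt of 6 (lithium alkoxide and lithium acetylide) | [Li]C#C/C(C)=C/CO[Li] | intermediate
14 | (1S,4S)-4-(tert-butyldimethylsilyloxy)-1-[(3E)-5-hydroxy-3-methylpent-3-en-1-yn-1-yl]-2,6,6-trimethylcyclohex-2-en-1-ol | OC/C=C(C)/C#C[C@]1(O)C(C)(C)C[C@H](O[Si](C)(C)C(C)(C)C)C=C1C | intermediate
15 | (2E)-5-[(1S,4S)-4-(tert-butyldimethylsilyloxy)-1-hydroxy-2,6,6-trimethylcyclohex-2-en-1-yl]-3-methylpent-2-en-4-yn-1-yl acetate | CC(=O)OC/C=C(C)/C#C[C@]1(O)C(C)(C)C[C@H](O[Si](C)(C)C(C)(C)C)C=C1C | intermediate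
16 | (2E)-5-[(1R,2R,5S,6R)-5-(tert-butyldimethylsilyloxy)-2-hydroxy-1,3,3-trimethyl-7-oxabicyclo[4.1.0]heptan-2-yl]-3-methylpent-2-en-4-yn-1-yl acetate | CC(=O)OC/C=C(C)/C#C[C@]1(O)C(C)(C)C[C@H](O[Si](C)(C)C(C)(C)C)[C@H]2O[C@@]12C | intermediate
17 | (1S,2R,4S)-4-(tert-butyldimethylsilyloxy)-1-[(1E,3E)-5-hydroxy-3-methylpenta-1,3-dien-1-yl]-2,6,6-trimethylcyclohexane-1,2-diol | OC/C=C(C)/C=C/[C@]1(O)C(C)(C)C[C@H](O[Si](C)(C)C(C)(C)C)C[C@@]1(C)O | intermediate
18 | (2E,4E)-5-[(1S,2R,4S)-4-(tert-butyldimethylsilyloxy)-1,2-dihydroxy-2,6,6-trimethylcyclohexyl]-3-methylpenta-2,4-dienal | O=C/C=C(C)/C=C/[C@]1(O)C(C)(C)C[C@H](O[Si](C)(C)C(C)(C)C)C[C@@]1(C)O | intermediate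
19 | (2E,4E)-5-[(1S,2R,4S)-4-(tert-butyldimethylsilyloxy)-2,6,6-trimethyl-1,2-bis(trimethylsilyloxy)cyclohexyl]-3-methylpenta-2,4-dienal | O=C/C=C(C)/C=C/[C@]1(O[Si](C)(C)C)C(C)(C)C[C@H](O[Si](C)(C)C(C)(C)C)C[C@@]1(C)O[Si](C)(C)C | intermediate
20 | ethyl (2E)-4-(diethoxyphosphoryl)-3-methylbut-2-enoate | CCOC(=O)/C=C(\C)CP(=O)(OCC)OCC | starting material
21 | lithium salt of 20 deprotonated at C4 | CCOC(=O)/C=C(\C)[CH-]P(=O)(OCC)OCC.[Li+] | intermediate
22 | ethyl (2E,4E,6E,8E)-9-[(1S,2R,4S)-4-(tert-butyldimethylsilyloxy)-2,6,6-trimethyl-1,2-bis(trimethylsilyloxy)cyclohexyl]-3,7-dimethylnona-2,4,6,8-tetraenoate | CCOC(=O)/C=C(C)/C=C/C=C(C)/C=C/[C@]1(O[Si](C)(C)C)C(C)(C)C[C@H](O[Si](C)(C)C(C)(C)C)C[C@@]1(C)O[Si](C)(C)C | intermediate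
23 | (2E,4E,6E,8E)-9-[(1S,2R,4S)-4-(tert-butyldimethylsilyloxy)-2,6,6-trimethyl-1,2-bis(trimethylsilyloxy)cyclohexyl]-3,7-dimethylnona-2,4,6,8-tetraen-1-ol | OC/C=C(C)/C=C/C=C(C)/C=C/[C@]1(O[Si](C)(C)C)C(C)(C)C[C@H](O[Si](C)(C)C(C)(C)C)C[C@@]1(C)O[Si](C)(C)C | intermediate
24 | (2E,4E,6E,8E)-9-[(1S,2R,4S)-4-(tert-butyldimethylsilyloxy)-2,6,6-trimethyl-1,2-bis(trimethylsilyloxy)cyclohexyl]-3,7-dimethylnona-2,4,6,8-tetraenal | O=C/C=C(C)/C=C/C=C(C)/C=C/[C@]1(O[Si](C)(C)C)C(C)(C)C[C@H](O[Si](C)(C)C(C)(C)C)C[C@@]1(C)O[Si](C)(C)C | intermediate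
25 | (1S,2R,4S)-4-(tert-butyldimethylsilyloxy)-1-[(1E,3E,5E,7E,9E)-10-iodo-3,7-dimethyldeca-1,3,5,7,9-pentaen-1-yl]-2,6,6-trimethyl-1,2-bis(trimethylsilyloxy)cyclohexane (ring A C21 pentaenyl iodide) | I/C=C/C=C(C)/C=C/C=C(C)/C=C/[C@]1(O[Si](C)(C)C)C(C)(C)C[C@H](O[Si](C)(C)C(C)(C)C)C[C@@]1(C)O[Si](C)(C)C | intermediate
26 | trimethylaluminium | C[Al](C)C | starting material
27 | [(1E,3E,5E)-8-[(4R)-4-(tert-butyldimethylsilyloxy)-2,6,6-trimethylcyclohex-1-en-1-yl]-2,6-dimethylocta-1,3,5-trien-7-yn-1-yl]dimethylalumane | CC1=C(C#C/C(C)=C/C=C/C(C)=C/[Al](C)C)C(C)(C)C[C@H](O[Si](C)(C)C(C)(C)C)C1 | intermediate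
28 | chloro[(1E,3E,5E)-8-[(4R)-4-(tert-butyldimethylsilyloxy)-2,6,6-trimethylcyclohex-1-en-1-yl]-2,6-dimethylocta-1,3,5-trien-7-yn-1-yl]zinc | CC1=C(C#C/C(C)=C/C=C/C(C)=C/[Zn]Cl)C(C)(C)C[C@H](O[Si](C)(C)C(C)(C)C)C1 | intermediate
29 | (3S,5R,6S,3'R)-3,3'-bis(tert-butyldimethylsilyloxy)-5,6-bis(trimethylsilyloxy)-7',8'-didehydro-5,6-dihydro-β,β-carotene | CC1=C(C#C/C(C)=C/C=C/C(C)=C/C=C/C=C(C)/C=C/C=C(C)/C=C/[C@]2(O[Si](C)(C)C)C(C)(C)C[C@H](O[Si](C)(C)C(C)(C)C)C[C@@]2(C)O[Si](C)(C)C)C(C)(C)C[C@H](O[Si](C)(C)C(C)(C)C)C1 | intermediate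
30 | (3S,5R,6S,3'R)-7',8'-didehydro-5,6-dihydro-β,β-carotene-3,5,6,3'-tetrol | CC1=C(C#C/C(C)=C/C=C/C(C)=C/C=C/C=C(C)/C=C/C=C(C)/C=C/[C@]2(O)C(C)(C)C[C@H](O)C[C@@]2(C)O)C(C)(C)C[C@H](O)C1 | target

**Step count and risks**

Total step count: 20. Longest linear sequence: 14 steps (steps 1, 2 and 9 to 20).

Most likely to fail, first: step 19. The alkenyl metal may be lost to protonolysis before it couples, carbometalation may spread to the wrong alkyne carbon, or the Lewis-acidic mixture may scramble the polyene geometry. The two halves would then be joined at the central C15=C15' double bond by a Wittig reaction instead. This fallback sets out from aldehyde 8 and uses 21 and 24 of the main route. Horner–Wadsworth–Emmons reaction of 8 with 21 (THF, DMPU, −78 → 0 °C) should give the ring B C20 trienynoate ester F1. Reduction with i-Bu2AlH (CH2Cl2, −78 °C) should give the allylic alcohol F2, and PPh3·HBr (CH2Cl2, 0 °C) the triphenylphosphonium bromide F3. Its ylide (NaOMe, CH2Cl2/MeOH, 0 °C) would be condensed with aldehyde 24, and the E/Z mixture at the new central bond equilibrated thermally to the all-E isomer. That isomer is compound 29, where the route is rejoined before step 20.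

Second: step 12. Hydride attack at the hindered C4 of the epoxide may lag behind the other two reductions, and forcing it may erode regiocontrol or the silyl ether. The three tasks would then be divided between two reagents of different character, with an isolated intermediate. Setting out from 16, LiBHEt3 (THF, 0 → 25 °C) is a far more nucleophilic hydride that opens hindered epoxides by SN2 attack at the less substituted carbon and also cleaves the acetate; it should give the alkynyl triol F4. NaAlH2(OCH2CH2OMe)2 (THF, 0 → 25 °C) would then carry out only the hydroxyl-directed trans reduction of the propargylic alkyne, which returns the route to 17.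

Third: step 3. Hydride may add sluggishly at the β-carbon next to the silyloxy group, or the hindered, borane-complexed enolate may resist O-sulfonylation. The triflate would then be made by deprotonation of the saturated ketone. Setting out from 1, baker's yeast (sucrose, water, 30 °C) reduces the ring C=C to the diketone (6R)-2,2,6-trimethylcyclohexane-1,4-dione F5. Hydrogenation of its unhindered carbonyl (H2, Raney Ni, MeOH) should give mainly the trans hydroxy ketone (4R,6R)-4-hydroxy-2,2,6-trimethylcyclohexan-1-one F6. Silylation (TBSCl, imidazole, DMF) gives the silyl ether (4R,6R)-4-(tert-butyldimethylsilyloxy)-2,2,6-trimethylcyclohexan-1-one F7. LiN(i-Pr)2 (THF, −78 °C) followed by PhNTf2 then forms the same enolate 4 and from it triflate 5, where the route is rejoined; compound 3 is still made by steps 1 and 2 for ring A.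

**Further compounds**

F1 | step 19 | ethyl (2E,4E,6E)-9-[(4R)-4-(tert-butyldimethylsilyloxy)-2,6,6-trimethylcyclohex-1-en-1-yl]-3,7-dimethylnona-2,4,6-trien-8-ynoate | CC1=C(C#C/C(C)=C/C=C/C(C)=C/C(=O)OCC)C(C)(C)C[C@H](O[Si](C)(C)C(C)(C)C)C1
F2 | step 19 | (2E,4E,6E)-9-[(4R)-4-(tert-butyldimethylsilyloxy)-2,6,6-trimethylcyclohex-1-en-1-yl]-3,7-dimethylnona-2,4,6-trien-8-yn-1-ol | CC1=C(C#C/C(C)=C/C=C/C(C)=C/CO)C(C)(C)C[C@H](O[Si](C)(C)C(C)(C)C)C1
F3 | step 19 | [(2E,4E,6E)-9-[(4R)-4-(tert-butyldimethylsilyloxy)-2,6,6-trimethylcyclohex-1-en-1-yl]-3,7-dimethylnona-2,4,6-trien-8-yn-1-yl]triphenylphosphonium bromide | CC1=C(C#C/C(C)=C/C=C/C(C)=C/C[P+](c2ccccc2)(c2ccccc2)c2ccccc2)C(C)(C)C[C@H](O[Si](C)(C)C(C)(C)C)C1.[Br-]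
F4 | step 12 | (1R,2R,4S)-4-(tert-butyldimethylsilyloxy)-1-[(3E)-5-hydroxy-3-methylpent-3-en-1-yn-1-yl]-2,6,6-trimethylcyclohexane-1,2-diol | OC/C=C(C)/C#C[C@]1(O)C(C)(C)C[C@H](O[Si](C)(C)C(C)(C)C)C[C@@]1(C)O
F5 | step 3 | (6R)-2,2,6-trimethylcyclohexane-1,4-dione | C[C@@H]1CC(=O)CC(C)(C)C1=O
F6 | step 3 | (4R,6R)-4-hydroxy-2,2,6-trimethylcyclohexan-1-one | C[C@@H]1C[C@@H](O)CC(C)(C)C1=O
F7 | step 3 | (4R,6R)-4-(tert-butyldimethylsilyloxy)-2,2,6-trimethylcyclohexan-1-one | C[C@@H]1C[C@@H](O[Si](C)(C)C(C)(C)C)CC(C)(C)C1=O
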